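## Retrosynthetic overview

1. Ring A (C3a, C4, C5, C6, C7, C7a) carries oxygen on C4, C6 and C7a. It carries carbon on C3a (C3 of ring B), C5 (the C10 side chain) and C7 (the aroyl carbon of ring C). This alternation is that of a folded 3,5,7-triketo ester, so ring A is cut at C7–C7a back to a 3-prenyl-5-alkyl-6-aroylmethyl-4-hydroxy-2-pyrone.
2. Ring B is cut at O1–C2. 5-exo opening of an (R)-prenyl epoxide (Shi epoxidation) by the C7a oxygen sets (2S). The C4 methyl ether is placed earlier, on the only hydroxyl para to the ketone.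
3. The pyrone comes from aroylation of its C6 methyl group with the ring C ester and Tsuji–Trost prenylation at pyrone C3. The ring itself comes from lactonisation of the diketo acid made by carboxylating a 3-alkylated acetylacetone.
4. The side-chain stereocentre is taken from the chiral pool: (R)-limonene oxide is ring-cleaved, methylenated and shortened by decarboxylative iodination to the alkylating iodide.
5. Ring order: ring C (bought), the pyrone (temporary ring), ring A, ring B.

Key step: step 11

Assumption: commercial (+)-limonene 1,2-oxide is the cis/trans epoxide mixture derived from (R)-limonene. Both epoxide isomers give the same keto aldehyde, so only C4 matters.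

Remark: the labels C2–C7a are the benzofuran numbers of the target and are used for the same carbons in all precursors. The side-chain descriptor alternates between R and S only because substituent priorities change. No bond at that centre is ever broken.

## Route

Step 1
Reactants: 1 (+)-limonene 1,2-oxide, (4R)-1-methyl-4-(prop-1-en-2-yl)-7-oxabicyclo[4.1.0]heptane (cis/trans mixture)
Product: 2 (3R)-6-oxo-3-(prop-1-en-2-yl)heptanal
Conditions: H5IO6 (1.1 equiv), THF–H2O, 0 °C to rt
Reagents that add atoms: water, O
Why: Epoxide hydrolysis followed in the same flask by periodate glycol cleavage cuts the oxygenated C–C bond of the cyclohexane, the isopropenyl group is inert, and the stereocentre is carried over unchanged from the chiral pool.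

Step 2
Reactants: 2 (3R)-6-oxo-3-(prop-1-en-2-yl)heptanal
Product: 3 (3R)-6-oxo-3-(prop-1-en-2-yl)heptanoic acid
Conditions: NaClO2, NaH2PO4, 2-methylbut-2-ene (large excess), t-BuOH–H2O, 0 °C to rt
Reagents that add atoms: sodium chlorite, [Na+].[O-]Cl=O
Why: The Pinnick oxidation converts only the aldehyde, the excess scavenger alkene takes up the hypochlorous acid before it can reach the isopropenyl group, and the weakly acidic medium avoids the intramolecular aldol reaction of 2.

Step 3
Reactants: 3 (3R)-6-oxo-3-(prop-1-en-2-yl)heptanoic acid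
Product: 4 (3R)-6-methyl-3-(prop-1-en-2-yl)hept-6-enoic acid
Conditions: Ph3PCH3Br (2.5 equiv), KOt-Bu (3.5 equiv), THF, 0 °C to rt; 1 M HCl work-up
Reagents that add atoms: methyltriphenylphosphonium bromide, C[P+](c1ccccc1)(c1ccccc1)c1ccccc1.[Br-]
Why: Wittig methylenation of the methyl ketone tolerates the carboxylate salt, and the stereocentre lies beta to the carboxylate and gamma to the ketone, so it cannot epimerise.

Step 4
Reactants: 4 (3R)-6-methyl-3-(prop-1-en-2-yl)hept-6-enoic acid
Product: 6 (3S)-3-(iodomethyl)-2,6-dimethylhepta-1,6-diene, via Barton ester 5 (not isolated)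
Conditions: 1-hydroxypyridine-2(1H)-thione, DCC, CH2Cl2, 0 °C, dark; then CHI3 (1.5 equiv), tungsten lamp, rt
Reagents that add atoms: iodoform, IC(I)I; 1-hydroxypyridine-2(1H)-thione, On1ccccc1=S (its atoms are held only in 5)
Why: In the Barton decarboxylative iodination the primary radical is trapped by concentrated iodoform much faster than it can cyclise onto the hindered 5-methyl-5-hexenyl alkene or undergo a vinyl shift, and the stereocentre next to the radical carbon is not involved.

Step 5
Reactants: 6 (3S)-3-(iodomethyl)-2,6-dimethylhepta-1,6-diene; 7 acetylacetone (3 equiv)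
Product: 8 3-[(2R)-5-methyl-2-(prop-1-en-2-yl)hex-5-en-1-yl]pentane-2,4-dione
Conditions: Cs2CO3 (1.5 equiv), DMF, 55 °C
Reagents that add atoms: none
Why: In this SN2 C-alkylation the soft iodide leaving group favours carbon over oxygen attack, and the low basicity of the caesium enolate suppresses E2 loss of the allylic beta-hydrogen.

Step 6
Reactants: 8 3-[(2R)-5-methyl-2-(prop-1-en-2-yl)hex-5-en-1-yl]pentane-2,4-dione
Product: 9 3,5-dioxo-4-[(2R)-5-methyl-2-(prop-1-en-2-yl)hex-5-en-1-yl]hexanoic acid (C4 labile, keto/enol mixture)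
Conditions: LiN(i-Pr)2 (2.3 equiv), THF, –78 to 0 °C; dry CO2, –78 °C; cold 1 M HCl
Reagents that add atoms: carbon dioxide, O=C=O
Why: In this beta-diketone dianion carboxylation, double deprotonation leaves the terminal carbanion as the far more nucleophilic site, so CO2 is taken up at the methyl carbon, and the labile C4 centre disappears in the next step.

Step 7
Reactants: 9 3,5-dioxo-4-[(2R)-5-methyl-2-(prop-1-en-2-yl)hex-5-en-1-yl]hexanoic acid
Product: 10 4-hydroxy-6-methyl-5-[(2R)-5-methyl-2-(prop-1-en-2-yl)hex-5-en-1-yl]-2H-pyran-2-one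
Conditions: 1,1'-carbonyldiimidazole (1.3 equiv), THF, 0 °C to rt; dilute HCl work-up
Reagents that add atoms: none
Why: The acyl imidazolide is O-acylated by the enol of the C5 ketone (6-exo-trig lactonisation of a 3,5-diketo acid), tautomerisation to the 4-hydroxy-2-pyrone drives the closure, and the absence of strong acid spares both alkenes.

Step 8
Reactants: 10 4-hydroxy-6-methyl-5-[(2R)-5-methyl-2-(prop-1-en-2-yl)hex-5-en-1-yl]-2H-pyran-2-one
Product: 11 4-hydroxy-6-methyl-5-[(2R)-5-methyl-2-(prop-1-en-2-yl)hex-5-en-1-yl]-3-(3-methylbut-2-en-1-yl)-2H-pyran-2-one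
Conditions: prenyl acetate (1.2 equiv), Pd(PPh3)4 (5 mol %), DBU (1.1 equiv), toluene, 60 °C
Reagents that add atoms: 3-methylbut-2-en-1-yl acetate, CC(C)=CCOC(C)=O
Why: In this Tsuji–Trost allylation the soft pyrone anion attacks the unsubstituted terminus of the 1,1-dimethylallyl palladium complex, and any O-prenyl ether formed kinetically is re-ionised by zerovalent palladium, so the C3-prenyl product should collect as the thermodynamic sink.

Step 9
Reactants: 12 methyl 3-hydroxybenzoate
Product: 13 methyl 3-(methoxymethoxy)benzoate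
Conditions: MOMCl (1.3 equiv), i-Pr2NEt, CH2Cl2, 0 °C to rt
Reagents that add atoms: chloromethyl methyl ether, COCCl
Why: Phenol O-alkylation gives an acetal ether that withstands the amide base, the magnesium methoxide and the oxidant used later.

Step 10
Reactants: 11 4-hydroxy-6-methyl-5-[(2R)-5-methyl-2-(prop-1-en-2-yl)hex-5-en-1-yl]-3-(3-methylbut-2-en-1-yl)-2H-pyran-2-one; 13 methyl 3-(methoxymethoxy)benzoate (1.1 equiv)
Product: 14 4-hydroxy-6-{2-[3-(methoxymethoxy)phenyl]-2-oxoethyl}-5-[(2R)-5-methyl-2-(prop-1-en-2-yl)hex-5-en-1-yl]-3-(3-methylbut-2-en-1-yl)-2H-pyran-2-one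
Conditions: LiN(i-Pr)2 (3.3 equiv), THF, –78 °C; then 13, –78 to 0 °C; cold 0.5 M HCl
Reagents that add atoms: none
Why: Only the C6 methyl group is vinylogously activated by the lactone carbonyl, so the pyrone O,C-dianion forms there and is acylated by the ester (lateral Claisen-type acylation), while the third equivalent of base deprotonates the more acidic product and prevents a second addition.

Step 11
Reactants: 14 4-hydroxy-6-{2-[3-(methoxymethoxy)phenyl]-2-oxoethyl}-5-[(2R)-5-methyl-2-(prop-1-en-2-yl)hex-5-en-1-yl]-3-(3-methylbut-2-en-1-yl)-2H-pyran-2-one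
Product: 16 {2,4,6-trihydroxy-3-[(2R)-5-methyl-2-(prop-1-en-2-yl)hex-5-en-1-yl]-5-(3-methylbut-2-en-1-yl)phenyl}[3-(methoxymethoxy)phenyl]methanone, via open-chain methyl triketo ester 15 (not isolated)
Conditions: Mg(OMe)2 (8 equiv), degassed MeOH, reflux, Ar; cold 1 M HCl work-up
Reagents that add atoms: magnesium methoxide, C[O-].C[O-].[Mg+2] (one methoxy group, held only in 15)
Why: Methoxide delivered from the Lewis-acidic magnesium centre adds to the lactone carbonyl (the future C7a) and opens the pyrone to the chelated methyl 3,5,7-triketo ester 15, in which the C7 methylene between two ketones is the most acidic carbon. Its enolate attacks the ester carbonyl in an intramolecular Claisen condensation, a 6-exo-trig acyl substitution that forms C7–C7a, expels methoxide and gives a 2-aroylcyclohexane-1,3,5-trione that enolises at once to aromatic ring A. The closest known reaction type is the Mg(OMe)2-induced recyclisation of 6-(2-oxoalkyl)-4-hydroxy-2-pyrones and of 3,5,7-triketo esters to acylphloroglucinols, but here the chain is alkylated at both C3a and C5, which is more substitution than the usual cases carry, so ring opening should be slower. No stereocentre is created, the labile C3a and C5 centres of 15 vanish on aromatisation, and the side-chain centre is remote from every acidic position. The selectivity needed is Claisen against aldol folding: in the aldol mode C3a, which already bears the prenyl group and the ester, would attack the aryl ketone to give a quaternary adduct that cannot aromatise and so stays reversible, whereas the Claisen product is removed irreversibly as a chelated phenoxide. The same substitution places the prenyl group on C3a and the side chain on C5 without any C-alkylation of an arene.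

Step 12
Reactants: 16 {2,4,6-trihydroxy-3-[(2R)-5-methyl-2-(prop-1-en-2-yl)hex-5-en-1-yl]-5-(3-methylbut-2-en-1-yl)phenyl}[3-(methoxymethoxy)phenyl]methanone
Product: 17 {2,6-dihydroxy-4-methoxy-3-[(2R)-5-methyl-2-(prop-1-en-2-yl)hex-5-en-1-yl]-5-(3-methylbut-2-en-1-yl)phenyl}[3-(methoxymethoxy)phenyl]methanone
Conditions: TMSCHN2 (1.05 equiv), toluene–MeOH 4:1, 0 °C
Reagents that add atoms: (trimethylsilyl)diazomethane, C[Si](C)(C)C=[N+]=[N-]
Why: Diazoalkane O-methylation starts with proton transfer and therefore picks the most acidic hydroxyl, which is C4–OH (para to the ketone, a vinylogous acid with no hydrogen bond to the carbonyl), and the neutral medium excludes dearomatising C-methylation.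

Step 13
Reactants: 17 {2,6-dihydroxy-4-methoxy-3-[(2R)-5-methyl-2-(prop-1-en-2-yl)hex-5-en-1-yl]-5-(3-methylbut-2-en-1-yl)phenyl}[3-(methoxymethoxy)phenyl]methanone
Product: 18 5-methoxy-2-[3-(methoxymethoxy)benzoyl]-4-[(2R)-5-methyl-2-(prop-1-en-2-yl)hex-5-en-1-yl]-6-(3-methylbut-2-en-1-yl)benzene-1,3-diyl diacetate
Conditions: Ac2O (4 equiv), Et3N, DMAP (cat.), CH2Cl2, rt
Reagents that add atoms: acetic anhydride, CC(=O)OC(C)=O
Why: DMAP-catalysed acetylation masks the two oxidation-prone phenols of ring A for the dioxirane step and keeps the C7a oxygen from reacting before the epoxide is in place.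

Step 14
Reactants: 18 5-methoxy-2-[3-(methoxymethoxy)benzoyl]-4-[(2R)-5-methyl-2-(prop-1-en-2-yl)hex-5-en-1-yl]-6-(3-methylbut-2-en-1-yl)benzene-1,3-diyl diacetate
Product: 19 4-{[(2R)-3,3-dimethyloxiran-2-yl]methyl}-5-methoxy-2-[3-(methoxymethoxy)benzoyl]-6-[(2R)-5-methyl-2-(prop-1-en-2-yl)hex-5-en-1-yl]benzene-1,3-diyl diacetate
Conditions: D-fructose-derived Shi ketone (1,2:4,5-di-O-isopropylidene-β-D-erythro-2,3-hexodiulo-2,6-pyranose, 0.3 equiv), 2KHSO5·KHSO4·K2SO4 (1.1 equiv of KHSO5, slow addition), K2CO3, n-Bu4NHSO4 (cat.), MeCN–CH2(OMe)2/aq. Na2B4O7–Na2H2EDTA buffer (pH about 10), –10 to 0 °C, stopped when 18 is consumed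
Reagents that add atoms: potassium peroxymonosulfate, [K+].[O-]S(=O)(=O)OO
Why: In the Shi epoxidation the chiral dioxirane meets the trisubstituted prenyl alkene through its spiro transition state on the face that gives the (R)-epoxide (reagent control), and with limited oxidant this more nucleophilic alkene should react ahead of the two 1,1-disubstituted ones.

Step 15
Reactants: 19 4-{[(2R)-3,3-dimethyloxiran-2-yl]methyl}-5-methoxy-2-[3-(methoxymethoxy)benzoyl]-6-[(2R)-5-methyl-2-(prop-1-en-2-yl)hex-5-en-1-yl]benzene-1,3-diyl diacetate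
Product: 21 {(2S)-6-hydroxy-2-(2-hydroxypropan-2-yl)-4-methoxy-5-[(2R)-5-methyl-2-(prop-1-en-2-yl)hex-5-en-1-yl]-2,3-dihydro-1-benzofuran-7-yl}[3-(methoxymethoxy)phenyl]methanone, via epoxy diphenol 20 (not isolated)
Conditions: K2CO3 (0.3 equiv), MeOH, 0 °C to 40 °C
Reagents that add atoms: none
Why: Base-catalysed methanolysis frees both phenols, only the C7a phenoxide can reach the epoxide (C4 is a methyl ether), and it opens the less hindered secondary carbon in a 5-exo-tet SN2 reaction with inversion, which turns the (R)-epoxide into (2S) and closes ring B.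

Step 16
Reactants: 21 {(2S)-6-hydroxy-2-(2-hydroxypropan-2-yl)-4-methoxy-5-[(2R)-5-methyl-2-(prop-1-en-2-yl)hex-5-en-1-yl]-2,3-dihydro-1-benzofuran-7-yl}[3-(methoxymethoxy)phenyl]methanone
Product: 22 {(2S)-6-hydroxy-2-(2-hydroxypropan-2-yl)-4-methoxy-5-[(2R)-5-methyl-2-(prop-1-en-2-yl)hex-5-en-1-yl]-2,3-dihydro-1-benzofuran-7-yl}(3-hydroxyphenyl)methanone (CNP0263422.2)
Conditions: HCl (about 1 M) in MeOH, rt to 35 °C, monitored closely
Reagents that add atoms: none
Why: Acid-catalysed acetal solvolysis cleaves the aryl MOM ether through its oxocarbenium ion at an acidity that should be too low to protonate the 1,1-disubstituted alkenes or to ionise the tertiary alcohol, and neither stereocentre is touched.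

## Compound list

1 | (+)-limonene 1,2-oxide, (4R), cis/trans mixture | CC12CC[C@H](CC1O2)C(C)=C | starting material
2 | (3R)-6-oxo-3-(prop-1-en-2-yl)heptanal | CC(=O)CC[C@H](CC=O)C(C)=C | intermediate
3 | (3R)-6-oxo-3-(prop-1-en-2-yl)heptanoic acid | CC(=O)CC[C@H](CC(=O)O)C(C)=C | intermediate
4 | (3R)-6-methyl-3-(prop-1-en-2-yl)hept-6-enoic acid | C=C(C)CC[C@H](CC(=O)O)C(C)=C | intermediate
5 | 2-thioxopyridin-1(2H)-yl (3R)-6-methyl-3-(prop-1-en-2-yl)hept-6-enoate (Barton ester) | C=C(C)CC[C@H](CC(=O)On1ccccc1=S)C(C)=C | intermediate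
6 | (3S)-3-(iodomethyl)-2,6-dimethylhepta-1,6-diene | C=C(C)CC[C@H](CI)C(C)=C | intermediate
7 | acetylacetone | CC(=O)CC(C)=O | starting material
8 | 3-[(2R)-5-methyl-2-(prop-1-en-2-yl)hex-5-en-1-yl]pentane-2,4-dione | C=C(C)CC[C@H](CC(C(C)=O)C(C)=O)C(C)=C | intermediate
9 | 3,5-dioxo-4-[(2R)-5-methyl-2-(prop-1-en-2-yl)hex-5-en-1-yl]hexanoic acid (C4 labile) | C=C(C)CC[C@H](CC(C(C)=O)C(=O)CC(=O)O)C(C)=C | intermediate
10 | 4-hydroxy-6-methyl-5-[(2R)-5-methyl-2-(prop-1-en-2-yl)hex-5-en-1-yl]-2H-pyran-2-one | C=C(C)CC[C@H](CC1=C(C)OC(=O)C=C1O)C(C)=C | intermediate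
11 | 3-prenyl derivative of 10 | C=C(C)CC[C@H](CC1=C(C)OC(=O)C(CC=C(C)C)=C1O)C(C)=C | intermediate
12 | methyl 3-hydroxybenzoate | COC(=O)c1cccc(O)c1 | starting material
13 | methyl 3-(methoxymethoxy)benzoate | COCOc1cccc(C(=O)OC)c1 | intermediate
14 | 3-prenyl-5-side-chain-6-aroylmethyl-4-hydroxy-2-pyrone (key-step precursor) | C=C(C)CC[C@H](CC1=C(CC(=O)c2cccc(OCOC)c2)OC(=O)C(CC=C(C)C)=C1O)C(=C)C | intermediate
15 | methyl 7-[3-(methoxymethoxy)phenyl]-4-[(2R)-5-methyl-2-(prop-1-en-2-yl)hex-5-en-1-yl]-2-(3-methylbut-2-en-1-yl)-3,5,7-trioxoheptanoate (magnesium chelate, C2 and C4 labile) | C=C(C)CC[C@H](CC(C(=O)CC(=O)c1cccc(OCOC)c1)C(=O)C(CC=C(C)C)C(=O)OC)C(=C)C | intermediate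
16 | 3-side-chain-5-prenyl-2,4,6-trihydroxybenzophenone, ring C as MOM ether (key-step product) | C=C(C)CC[C@H](Cc1c(O)c(CC=C(C)C)c(O)c(C(=O)c2cccc(OCOC)c2)c1O)C(=C)C | intermediate
17 | 4-O-methyl ether of 16 | C=C(C)CC[C@H](Cc1c(O)c(C(=O)c2cccc(OCOC)c2)c(O)c(CC=C(C)C)c1OC)C(=C)C | intermediate
18 | diacetate of 17 | C=C(C)CC[C@H](Cc1c(OC(C)=O)c(C(=O)c2cccc(OCOC)c2)c(OC(C)=O)c(CC=C(C)C)c1OC)C(=C)C | intermediate
19 | (R)-prenyl epoxide of 18 | C=C(C)CC[C@H](Cc1c(OC(C)=O)c(C(=O)c2cccc(OCOC)c2)c(OC(C)=O)c(C[C@H]2OC2(C)C)c1OC)C(=C)C | intermediate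
20 | epoxy diphenol (19 without the acetyl groups) | C=C(C)CC[C@H](Cc1c(O)c(C(=O)c2cccc(OCOC)c2)c(O)c(C[C@H]2OC2(C)C)c1OC)C(=C)C | intermediate
21 | MOM ether of the target, (2S), side chain (2R) | C=C(C)CC[C@H](Cc1c(O)c(C(=O)c2cccc(OCOC)c2)c2c(c1OC)C[C@@H](C(C)(C)O)O2)C(=C)C | intermediate
22 | CNP0263422.2 | C=C(C)CC[C@H](Cc1c(O)c(C(=O)c2cccc(O)c2)c2c(c1OC)C[C@@H](C(C)(C)O)O2)C(=C)C | target

## Step count and risks

Total step count: 16. Longest linear sequence: 15 (steps 1–8 and 10–16); step 9 is the side branch.

**Step 11.** The pyrone is present as its electron-rich 4-oxyanion and is flanked by alkyl groups, so methoxide addition to the lactone may be too slow. Once the chain is open, methoxide may also cleave its alpha-alkylated beta-diketone units by retro-Claisen fragmentation before C7 reaches C7a.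

The fallback sets out from 14 and comes back at 17. It removes the negative charge before the folding. Mitsunobu O-methylation of the pyrone hydroxyl of 14 (MeOH, PPh3, DIAD, THF) should give the 4-methoxy-2-pyrone F1, whose lactone stays neutral and more electrophilic in base. NaOMe in MeOH then opens it to the ring-opened (E)-beta-methoxy enoate F2. In F2 the C3a=C4 double bond inherited from the pyrone holds the ester and the chain cis, and one beta-diketone unit fewer can fragment. Methoxide attack at C4 is degenerate. The same C7–C7a Claisen closure and enolisation lead directly to 17, so step 12 is no longer needed.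

**Step 14.** Oxygen transfer to the two 1,1-disubstituted alkenes may compete with epoxidation of the prenyl group. The aryl acetates may also be hydrolysed at the buffered pH, after which the freed phenoxide would be oxidised.

The fallback sets out from 17 and comes back at 21. It replaces reagent control by substrate direction. With the phenols free, VO(acac)2 (5 mol %) and t-BuOOH (1.1 equiv) in CH2Cl2 at 0 °C to rt should deliver oxygen only to the alkene held next to the metal-bound C7a oxygen. This gives the epoxy diphenol 20 together with its (S)-epoxide epimer F3. Both close 5-exo in the flask, or on addition of K2CO3 in MeOH, to 21 and the (2R)-configured dihydrobenzofuran F4. The two products are diastereomers because of the fixed side-chain centre, so they can be separated by preparative HPLC, at the cost of the unwanted epimer.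

**Step 5.** SN2 displacement at the beta-branched carbon may be sluggish, so that O-alkylation of the enolate and E2 loss of HI take over.

The fallback sets out from 6 and comes back at 10. It uses a much more nucleophilic carbanion and builds the chain from the ester end. The dianion of methyl acetoacetate (NaH, then n-BuLi, THF, 0 °C) is alkylated at its gamma carbon by 6 to give methyl (6R)-9-methyl-3-oxo-6-(prop-1-en-2-yl)dec-9-enoate F5. Renewed deprotonation (LiN(i-Pr)2, 3.2 equiv, –78 °C) and gamma-acetylation with N-methoxy-N-methylacetamide give methyl 3,5-dioxo-4-[(2R)-5-methyl-2-(prop-1-en-2-yl)hex-5-en-1-yl]hexanoate F6. DBU in refluxing toluene then lactonises F6 to pyrone 10, so steps 5–7 are bypassed.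

## Further compounds

F1 | step 11 | 4-methoxy-2-pyrone (4-O-methyl ether of 14) | C=C(C)CC[C@H](CC1=C(CC(=O)c2cccc(OCOC)c2)OC(=O)C(CC=C(C)C)=C1OC)C(=C)C
F2 | step 11 | ring-opened (E)-beta-methoxy enoate, methyl ester | C=C(C)CC[C@H](CC(C(=O)CC(=O)c1cccc(OCOC)c1)/C(OC)=C(/CC=C(C)C)C(=O)OC)C(=C)C
F3 | step 14 | (S)-epoxide epimer of 20 | C=C(C)CC[C@H](Cc1c(O)c(C(=O)c2cccc(OCOC)c2)c(O)c(C[C@@H]2OC2(C)C)c1OC)C(=C)C
F4 | step 14 | (2R)-configured dihydrobenzofuran, C2 epimer of 21 | C=C(C)CC[C@H](Cc1c(O)c(C(=O)c2cccc(OCOC)c2)c2c(c1OC)C[C@H](C(C)(C)O)O2)C(=C)C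
F5 | step 5 | methyl (6R)-9-methyl-3-oxo-6-(prop-1-en-2-yl)dec-9-enoate | C=C(C)CC[C@H](CCC(=O)CC(=O)OC)C(C)=C
F6 | step 5 | methyl 3,5-dioxo-4-[(2R)-5-methyl-2-(prop-1-en-2-yl)hex-5-en-1-yl]hexanoate | C=C(C)CC[C@H](CC(C(C)=O)C(=O)CC(=O)OC)C(C)=C
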